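**Plan**
1. Cuts, in order: C2'–C3' (chain CH2 to the vinylic CH of the first chain alkene) gives (S)-2-vinylchroman 10 and the C39 (E)-iodoalkene 23; then O1–C2, C2=C1' and C4–C4a in 10; then C4'–CH3, C17'–C18' and C5'–C6' in 23.
2. Enabling feature: C2 of the pyran ring is fully substituted and O-bound, so C1'–C2' can be stored as a vinyl group on C2 whose terminal carbon takes boron; C3'=C4'(CH3) is a 2-methylalk-1-enyl end, which syn-methylalumination of a terminal alkyne delivers as the pure E iodide.
3. Forward, chroman half: 2,3-dimethylhydroquinone (benzene ring bought) plus methyl vinyl ketone, olefination to an E allylic carbonate, then the pyran ring closes by palladium-catalysed asymmetric allylic etherification (step 8).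
4. Forward, chain half: geranylgeranyl sulfone plus an ω-bromo farnesyl-propyne (C17'–C18'), desulfonylation, methylalumination–iodination (steps 9–16).
5. Union by one-pot hydroboration/B-alkyl Suzuki–Miyaura coupling (step 17), then desilylation (step 18).
6. Stereochemistry: C2 (R in the target) from the chiral bisphosphine ligand in step 8; the E alkenes at C7', C11', C19', C23', C27' are bought, C15'=C16' comes from E-selective SeO2 oxidation, C3'=C4' from syn-carboalumination and a stereoretentive coupling.

Key step: step 17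

Assumption: the (S,S)-configured ligand is taken to convert the E carbonate 9 into the 2S vinylchroman 10 in step 8; if the sense of induction proves opposite, the commercial (R,R)-ligand is used under the same conditions.

**Route**

Step 1
Reactants: 1 2,3-dimethylhydroquinone; 2 methyl vinyl ketone
Product: 3 2-methoxy-2,7,8-trimethylchroman-6-ol (racemic ketal)
Conditions: HC(OMe)3, cat. H2SO4, MeOH, 0 °C to rt, 1 in excess
Reagents that add atoms: trimethyl orthoformate COC(OC)OC
Why: Acid-catalysed Friedel–Crafts conjugate addition of the electron-rich hydroquinone to the enone (C4–C4a) with ring–chain ketalisation trapped by the orthoformate; the two free ring positions of 1 are equivalent, so the regiochemistry is unambiguous, and excess 1 limits double alkylation.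

Step 2
Reactants: 3 2-methoxy-2,7,8-trimethylchroman-6-ol
Product: 4 6-triisopropylsilyl ether of 3
Conditions: TIPSCl, imidazole, DMF, rt
Reagents that add atoms: triisopropylsilyl chloride CC(C)[Si](Cl)(C(C)C)C(C)C
Why: Silylation of the only free phenol; the bulky silyl ether should survive dilute acid, hydride, base and palladium catalysis and is removed by fluoride at the end.

Step 3
Reactants: 4 silyl ketal
Product: 5 2,7,8-trimethyl-6-(triisopropylsilyloxy)chroman-2-ol (hemiketal, ring–chain tautomer of the hydroxy ketone)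
Conditions: 1 M HCl, THF, rt
Reagents that add atoms: water O
Why: Acid hydrolysis of the mixed methyl ketal, to which the aryl triisopropylsilyl ether is stable under dilute acid.

Step 4
Reactants: 5 hemiketal
Product: 6 2,3-dimethyl-6-(3-oxobutyl)-4-(triisopropylsilyloxy)phenyl pivalate
Conditions: PivCl, Et3N, cat. DMAP, CH2Cl2, 0 °C to rt
Reagents that add atoms: pivaloyl chloride CC(C)(C)C(Cl)=O
Why: Acylation traps the open tautomer at the phenol (the tertiary hemiketal hydroxyl is too hindered), which frees the methyl ketone and masks the phenol so that it cannot add back to the enoate made in step 5.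

Step 5
Reactants: 6 keto pivalate
Product: 7 ethyl (E)-5-aryl-3-methylpent-2-enoate (aryl = 3,4-dimethyl-2-pivaloyloxy-5-triisopropylsilyloxyphenyl)
Conditions: (EtO)2P(O)CH2CO2Et, NaH, THF, 0 °C to reflux; E isomer separated by chromatography
Reagents that add atoms: triethyl phosphonoacetate CCOC(=O)CP(=O)(OCC)OCC
Why: Horner–Wadsworth–Emmons olefination of the methyl ketone forms C2=C1' and should favour the E enoate (ester trans to the larger arylethyl group); the minor Z isomer must be removed because alkene geometry feeds into the sense of step 8.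

Step 6
Reactants: 7 E enoate
Product: 8 6-[(E)-5-hydroxy-3-methylpent-3-en-1-yl]-2,3-dimethyl-4-(triisopropylsilyloxy)phenol
Conditions: i-Bu2AlH (excess), CH2Cl2, −78 to 0 °C; aqueous potassium sodium tartrate
Reagents that add atoms: none
Why: 1,2-Reduction of the enoate to the allylic alcohol and reductive cleavage of the aryl pivalate in one operation by the aluminium hydride, leaving alkene geometry and the silyl ether untouched.

Step 7
Reactants: 8 phenol allylic alcohol
Product: 9 (E)-5-[2-hydroxy-3,4-dimethyl-5-(triisopropylsilyloxy)phenyl]-3-methylpent-2-en-1-yl methyl carbonate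
Conditions: ClCO2Me (1.1 equiv), pyridine, CH2Cl2, −20 °C
Reagents that add atoms: methyl chloroformate COC(Cl)=O
Why: Chemoselective acylation: under neutral pyridine conditions the primary allylic alcohol reacts much faster than the phenol, which is flanked by two ortho substituents.

Step 8
Reactants: 9 phenol allyl carbonate
Product: 10 (S)-triisopropyl[(2,7,8-trimethyl-2-vinylchroman-6-yl)oxy]silane
Conditions: Pd2(dba)3·CHCl3 (cat.), (S,S)-N,N'-(cyclohexane-1,2-diyl)bis[2-(diphenylphosphino)benzamide] (cat.), AcOH, CH2Cl2, rt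
Reagents that add atoms: none
Why: Asymmetric Tsuji–Trost allylic etherification: zerovalent palladium ionises the carbonate (loss of CO2 and methanol) and the phenol closes the pyran ring by attack on the more substituted allyl terminus (six-membered ring instead of eight), the chiral ligand pocket choosing the face and so setting C2; the descriptor is S only because vinyl outranks the ring CH2, the spatial arrangement being that of the target.

Step 9
Reactants: 11 (2E,6E,10E)-geranylgeraniol
Product: 12 (2E,6E,10E)-geranylgeranyl bromide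
Conditions: PBr3, Et2O, −10 °C
Reagents that add atoms: phosphorus tribromide BrP(Br)Br
Why: SN2 bromination of the primary allylic alcohol at low temperature, which should keep the 2E geometry and avoid allylic transposition.

Step 10
Reactants: 12 geranylgeranyl bromide
Product: 13 (2E,6E,10E)-geranylgeranyl phenyl sulfone
Conditions: PhSO2Na, DMF, rt
Reagents that add atoms: sodium benzenesulfinate [Na+].[O-]S(=O)c1ccccc1
Why: S-Alkylation of the sulfinate by SN2 at the primary allylic bromide gives the allyl sulfone, whose α-carbon (the later C18') becomes the nucleophile of step 14.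

Step 11
Reactants: 14 (2E,6E)-farnesyl bromide
Product: 15 trimethyl[(5E,9E)-6,10,14-trimethylpentadeca-5,9,13-trien-1-yn-1-yl]silane
Conditions: 1-(trimethylsilyl)propyne, n-BuLi, THF, −78 to −20 °C; then 14, −78 °C to rt
Reagents that add atoms: 1-(trimethylsilyl)propyne CC#C[Si](C)(C)C
Why: Propargylic lithiation and SN2 alkylation at the primary allylic bromide form C5'–C6'; the silyl group steers reaction through the propargyl terminus and protects the alkyne until step 15.

Step 12
Reactants: 15 silyl enyne
Product: 16 (2E,6E,10E)-2,6,10-trimethyl-15-(trimethylsilyl)pentadeca-2,6,10-trien-14-yn-1-ol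
Conditions: SeO2 (cat.), t-BuOOH, salicylic acid (cat.), CH2Cl2, 0 °C to rt, stopped at partial conversion
Reagents that add atoms: tert-butyl hydroperoxide CC(C)(C)OO (oxygen, relayed by catalytic SeO2)
Why: SeO2 allylic oxidation (ene reaction then [2,3]-sigmatropic shift) attacks the most accessible terminal trisubstituted alkene at its E methyl group, giving the E allylic alcohol that later becomes C15'=C16'–C17'.

Step 13
Reactants: 16 allylic alcohol
Product: 17 [(5E,9E,13E)-15-bromo-6,10,14-trimethylpentadeca-5,9,13-trien-1-yn-1-yl]trimethylsilane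
Conditions: CBr4, PPh3, CH2Cl2, 0 °C
Reagents that add atoms: carbon tetrabromide BrC(Br)(Br)Br
Why: Appel bromination of the primary allylic alcohol under neutral conditions, which should keep the alkene geometry and the alkynylsilane intact.

Step 14
Reactants: 13 geranylgeranyl phenyl sulfone; 17 allylic bromide
Product: 19 silylated C38 enyne sulfone, via lithiated sulfone 18 (not isolated)
Conditions: n-BuLi, THF/DMPU, −78 °C; then 17, −78 to −20 °C
Reagents that add atoms: none
Why: Alkylation of the sulfone-stabilised allyl anion at its α-carbon by the primary allylic bromide (allyl sulfone coupling) forms C17'–C18' without touching any alkene; the new sulfone-bearing centre is racemic and is erased in step 15.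

Step 15
Reactants: 19 silylated C38 enyne sulfone
Product: 21 all-E C38 terminal alkyne, via silylated C38 alkyne 20 (not isolated)
Conditions: PdCl2(dppp) (cat.), LiEt3BH, THF, 0 °C; then MeOH, K2CO3, rt
Reagents that add atoms: none
Why: Palladium-catalysed hydride displacement of the allylic sulfone (π-allyl formation, hydride delivered to the less substituted terminus) removes sulfur with the alkene kept in place and E; methanolic carbonate then cleaves the alkynyl C–Si bond in the same flask.

Step 16
Reactants: 21 C38 terminal alkyne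
Product: 23 all-E C39 1-iodo-2-methylalkene, via alkenylalane 22 (not isolated)
Conditions: Me3Al, Cp2ZrCl2 (0.25 equiv), CH2Cl2, 0 °C to rt; then I2, THF, −30 to 0 °C
Reagents that add atoms: trimethylaluminium C[Al](C)C; iodine II
Why: Zirconium-catalysed syn-methylalumination of the terminal alkyne (Negishi carboalumination) puts CH3 on C4' and aluminium on C3', and iodinolysis with retention gives the E iodoalkene; the isolated trisubstituted alkenes are inert.

Step 17
Reactants: 10 (S)-2-vinylchroman silyl ether; 23 C39 (E)-iodoalkene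
Product: 25 plastochromanol 8 triisopropylsilyl ether, via B-alkyl-9-BBN borane 24 (not isolated)
Conditions: 9-BBN dimer, THF, rt; then 23, PdCl2(dppf)·CH2Cl2 (cat.), AsPh3 (cat.), Cs2CO3, DMF/THF/H2O, rt; 10 in slight excess
Reagents that add atoms: none
Why: 9-BBN adds to the monosubstituted vinyl group of 10 with boron on the terminal carbon C2', giving a primary alkylborane with no β-heteroatom; the base turns it into the borate, which transfers its primary alkyl group to the alkenylpalladium iodide formed by oxidative addition of zerovalent palladium into the C–I bond of 23, and reductive elimination forges C2'–C3'. The closest known reaction type is the one-pot hydroboration/B-alkyl Suzuki–Miyaura coupling of terminal alkenes with (E)-1-iodo-2-methylalkenes, a standard way to make trisubstituted alkenes in terpenoid and polyketide work. No ring is closed and no stereocentre is created: C2 carries no hydrogen and lies two bonds from boron, so it is untouched, and the E geometry of C3'=C4' is carried over from 23 because oxidative addition and reductive elimination both proceed with retention. The selectivities needed are hydroboration at the vinyl group only (secured by finishing it before the polyene iodide is added and by the low reactivity of 9-BBN toward trisubstituted alkenes), coupling faster than β-hydride elimination of the alkylpalladium (secured by the wide-bite-angle dppf ligand with AsPh3), and survival of the aryl silyl ether (secured by carbonate base at room temperature). The slight excess of 10 ensures that the more valuable iodide 23 is consumed.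

Step 18
Reactants: 25 plastochromanol 8 triisopropylsilyl ether
Product: 26 plastochromanol 8
Conditions: Bu4NF, AcOH, THF, 0 °C, under argon
Reagents that add atoms: none
Why: Fluoride cleavage of the aryl silyl ether; acetic acid buffering and exclusion of air should protect the electron-rich chromanol from phenoxide oxidation, and the polyene is inert.

**Compound list**

1 | 2,3-dimethylhydroquinone (2,3-dimethylbenzene-1,4-diol) | Cc1c(O)ccc(O)c1C | starting material
2 | methyl vinyl ketone | CC(=O)C=C | starting material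
3 | 2-methoxy-2,7,8-trimethylchroman-6-ol (racemic) | COC1(C)CCc2cc(O)c(C)c(C)c2O1 | intermediate
4 | triisopropyl[(2-methoxy-2,7,8-trimethylchroman-6-yl)oxy]silane (racemic) | COC1(C)CCc2cc(O[Si](C(C)C)(C(C)C)C(C)C)c(C)c(C)c2O1 | intermediate
5 | 2,7,8-trimethyl-6-(triisopropylsilyloxy)chroman-2-ol (racemic hemiketal) | CC1(O)CCc2cc(O[Si](C(C)C)(C(C)C)C(C)C)c(C)c(C)c2O1 | intermediate
6 | 2,3-dimethyl-6-(3-oxobutyl)-4-(triisopropylsilyloxy)phenyl pivalate | CC(=O)CCc1cc(O[Si](C(C)C)(C(C)C)C(C)C)c(C)c(C)c1OC(=O)C(C)(C)C | intermediate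
7 | ethyl (E)-5-[3,4-dimethyl-2-(pivaloyloxy)-5-(triisopropylsilyloxy)phenyl]-3-methylpent-2-enoate | CCOC(=O)/C=C(\C)CCc1cc(O[Si](C(C)C)(C(C)C)C(C)C)c(C)c(C)c1OC(=O)C(C)(C)C | intermediate
8 | 6-[(E)-5-hydroxy-3-methylpent-3-en-1-yl]-2,3-dimethyl-4-(triisopropylsilyloxy)phenol | OC/C=C(\C)CCc1cc(O[Si](C(C)C)(C(C)C)C(C)C)c(C)c(C)c1O | intermediate
9 | (E)-5-[2-hydroxy-3,4-dimethyl-5-(triisopropylsilyloxy)phenyl]-3-methylpent-2-en-1-yl methyl carbonate | COC(=O)OC/C=C(\C)CCc1cc(O[Si](C(C)C)(C(C)C)C(C)C)c(C)c(C)c1O | intermediate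
10 | (S)-triisopropyl[(2,7,8-trimethyl-2-vinylchroman-6-yl)oxy]silane | C=C[C@]1(C)CCc2cc(O[Si](C(C)C)(C(C)C)C(C)C)c(C)c(C)c2O1 | intermediate
11 | (2E,6E,10E)-geranylgeraniol | CC(C)=CCC/C(C)=C/CC/C(C)=C/CC/C(C)=C/CO | starting material
12 | (2E,6E,10E)-geranylgeranyl bromide | CC(C)=CCC/C(C)=C/CC/C(C)=C/CC/C(C)=C/CBr | intermediate
13 | (2E,6E,10E)-geranylgeranyl phenyl sulfone | CC(C)=CCC/C(C)=C/CC/C(C)=C/CC/C(C)=C/CS(=O)(=O)c1ccccc1 | intermediate
14 | (2E,6E)-farnesyl bromide | CC(C)=CCC/C(C)=C/CC/C(C)=C/CBr | starting material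
15 | trimethyl[(5E,9E)-6,10,14-trimethylpentadeca-5,9,13-trien-1-yn-1-yl]silane | CC(C)=CCC/C(C)=C/CC/C(C)=C/CCC#C[Si](C)(C)C | intermediate
16 | (2E,6E,10E)-2,6,10-trimethyl-15-(trimethylsilyl)pentadeca-2,6,10-trien-14-yn-1-ol | OC/C(C)=C/CC/C(C)=C/CC/C(C)=C/CCC#C[Si](C)(C)C | intermediate
17 | [(5E,9E,13E)-15-bromo-6,10,14-trimethylpentadeca-5,9,13-trien-1-yn-1-yl]trimethylsilane | BrC/C(C)=C/CC/C(C)=C/CC/C(C)=C/CCC#C[Si](C)(C)C | intermediate
18 | α-lithio derivative of geranylgeranyl phenyl sulfone | CC(C)=CCC/C(C)=C/CC/C(C)=C/CC/C(C)=C/C([Li])S(=O)(=O)c1ccccc1 | intermediate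
19 | trimethyl[(5E,9E,13E,17E,21E,25E)-6,10,14,18,22,26,30-heptamethyl-16-(phenylsulfonyl)hentriaconta-5,9,13,17,21,25,29-heptaen-1-yn-1-yl]silane (racemic at C16) | CC(C)=CCC/C(C)=C/CC/C(C)=C/CC/C(C)=C/C(C/C(C)=C/CC/C(C)=C/CC/C(C)=C/CCC#C[Si](C)(C)C)S(=O)(=O)c1ccccc1 | intermediate
20 | trimethyl[(5E,9E,13E,17E,21E,25E)-6,10,14,18,22,26,30-heptamethylhentriaconta-5,9,13,17,21,25,29-heptaen-1-yn-1-yl]silane | CC(C)=CCC/C(C)=C/CC/C(C)=C/CC/C(C)=C/CC/C(C)=C/CC/C(C)=C/CC/C(C)=C/CCC#C[Si](C)(C)C | intermediate
21 | (5E,9E,13E,17E,21E,25E)-6,10,14,18,22,26,30-heptamethylhentriaconta-5,9,13,17,21,25,29-heptaen-1-yne | CC(C)=CCC/C(C)=C/CC/C(C)=C/CC/C(C)=C/CC/C(C)=C/CC/C(C)=C/CC/C(C)=C/CCC#C | intermediate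
22 | dimethyl[(1E,5E,9E,13E,17E,21E,25E)-2,6,10,14,18,22,26,30-octamethylhentriaconta-1,5,9,13,17,21,25,29-octaen-1-yl]alane | CC(C)=CCC/C(C)=C/CC/C(C)=C/CC/C(C)=C/CC/C(C)=C/CC/C(C)=C/CC/C(C)=C/CC/C(C)=C/[Al](C)C | intermediate
23 | (1E,5E,9E,13E,17E,21E,25E)-1-iodo-2,6,10,14,18,22,26,30-octamethylhentriaconta-1,5,9,13,17,21,25,29-octaene | CC(C)=CCC/C(C)=C/CC/C(C)=C/CC/C(C)=C/CC/C(C)=C/CC/C(C)=C/CC/C(C)=C/CC/C(C)=C/I | intermediate
24 | (R)-9-{2-[2,7,8-trimethyl-6-(triisopropylsilyloxy)chroman-2-yl]ethyl}-9-borabicyclo[3.3.1]nonane | B1(CC[C@]3(C)CCc4cc(O[Si](C(C)C)(C(C)C)C(C)C)c(C)c(C)c4O3)C2CCCC1CCC2 | intermediate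
25 | (R)-triisopropyl({2,7,8-trimethyl-2-[(3E,7E,11E,15E,19E,23E,27E)-4,8,12,16,20,24,28,32-octamethyltritriaconta-3,7,11,15,19,23,27,31-octaen-1-yl]chroman-6-yl}oxy)silane | CC(C)=CCC/C(C)=C/CC/C(C)=C/CC/C(C)=C/CC/C(C)=C/CC/C(C)=C/CC/C(C)=C/CC/C(C)=C/CC[C@]1(C)CCc2cc(O[Si](C(C)C)(C(C)C)C(C)C)c(C)c(C)c2O1 | intermediate
26 | plastochromanol 8, (R)-2,7,8-trimethyl-2-[(3E,7E,11E,15E,19E,23E,27E)-4,8,12,16,20,24,28,32-octamethyltritriaconta-3,7,11,15,19,23,27,31-octaen-1-yl]chroman-6-ol | CC(C)=CCC/C(C)=C/CC/C(C)=C/CC/C(C)=C/CC/C(C)=C/CC/C(C)=C/CC/C(C)=C/CC/C(C)=C/CC[C@]1(C)CCc2cc(O)c(C)c(C)c2O1 | target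

**Count and risks**

Total steps: 18. Longest linear sequence: 10 (steps 1–8, 17, 18); the chain branch (steps 9–16) is convergent with it.

Step 8, risk: poor or reversed facial selectivity in the ring-closing allylic etherification, or erosion through incomplete equilibration of the π-allyl intermediates. The fallback sets out from 8 and fixes C2 by reagent control. Sharpless asymmetric epoxidation (Ti(OiPr)4, D-(−)-diethyl tartrate, t-BuOOH, 4 Å sieves, CH2Cl2, −20 °C) should give the (2R,3R)-epoxy alcohol F1. Camphorsulfonic acid (CH2Cl2, 0 °C) should then let the phenol open the epoxide at its tertiary carbon with inversion in a 6-exo closure, giving the chromanyl diol F2. NaIO4 (THF/H2O) would cleave the diol to the chroman-2-carbaldehyde F3, and Wittig methylenation (Ph3P=CH2, THF, 0 °C) would return to 10.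

Step 12, risk: poor site selectivity of the allylic oxidation among three trisubstituted alkenes, together with over-oxidation. The fallback sets out from 15 and replaces C–H oxidation by degradation and rebuilding of the terminal alkene. NBS in aqueous THF at 0 °C should form the terminal bromohydrin F4, which DBU closes to the terminal epoxide F5. HIO4 (THF/Et2O) cleaves this to the trisnor aldehyde F6. Wittig reaction with the stabilised ylide Ph3P=C(CH3)CO2Et (CH2Cl2, rt) should give the E enoate F7, and i-Bu2AlH (CH2Cl2, −78 °C) reduces it to rejoin the route at 16.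

Step 17, risk: slow transfer of the alkyl group from boron to palladium, with competing protodeboronation and reduction of the iodoalkene. The fallback sets out from 10 and changes the nucleophile from boron to zinc through isolated intermediates. Hydroboration with 9-BBN and oxidation with sodium perborate would give the primary alcohol F8, and I2/PPh3/imidazole the primary iodide F9. Zinc dust with LiCl in THF should insert to the alkylzinc iodide F10. Negishi coupling of F10 with 23 (Pd(OAc)2, 2-dicyclohexylphosphino-2',6'-dimethoxybiphenyl, THF, rt) forms the same C2'–C3' bond with retention of the E geometry and comes back to the route at 25.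

**Further compounds**

F1 | step 8 | 6-{2-[(2R,3R)-3-(hydroxymethyl)-2-methyloxiran-2-yl]ethyl}-2,3-dimethyl-4-(triisopropylsilyloxy)phenol | OC[C@H]1O[C@]1(C)CCc2cc(O[Si](C(C)C)(C(C)C)C(C)C)c(C)c(C)c2O
F2 | step 8 | (R)-1-[(S)-2,7,8-trimethyl-6-(triisopropylsilyloxy)chroman-2-yl]ethane-1,2-diol | OC[C@@H](O)[C@]1(C)CCc2cc(O[Si](C(C)C)(C(C)C)C(C)C)c(C)c(C)c2O1
F3 | step 8 | (S)-2,7,8-trimethyl-6-(triisopropylsilyloxy)chroman-2-carbaldehyde | O=C[C@]1(C)CCc2cc(O[Si](C(C)C)(C(C)C)C(C)C)c(C)c(C)c2O1
F4 | step 12 | (6E,10E)-3-bromo-2,6,10-trimethyl-15-(trimethylsilyl)pentadeca-6,10-dien-14-yn-2-ol (racemic) | CC(C)(O)C(Br)CC/C(C)=C/CC/C(C)=C/CCC#C[Si](C)(C)C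
F5 | step 12 | {(5E,9E)-12-(3,3-dimethyloxiran-2-yl)-6,10-dimethyldodeca-5,9-dien-1-yn-1-yl}trimethylsilane (racemic) | CC1(C)OC1CC/C(C)=C/CC/C(C)=C/CCC#C[Si](C)(C)C
F6 | step 12 | (4E,8E)-4,8-dimethyl-13-(trimethylsilyl)trideca-4,8-dien-12-ynal | O=CCC/C(C)=C/CC/C(C)=C/CCC#C[Si](C)(C)C
F7 | step 12 | ethyl (2E,6E,10E)-2,6,10-trimethyl-15-(trimethylsilyl)pentadeca-2,6,10-trien-14-ynoate | CCOC(=O)/C(C)=C/CC/C(C)=C/CC/C(C)=C/CCC#C[Si](C)(C)C
F8 | step 17 | (S)-2-[2,7,8-trimethyl-6-(triisopropylsilyloxy)chroman-2-yl]ethan-1-ol | OCC[C@]1(C)CCc2cc(O[Si](C(C)C)(C(C)C)C(C)C)c(C)c(C)c2O1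
F9 | step 17 | (S)-{[2-(2-iodoethyl)-2,7,8-trimethylchroman-6-yl]oxy}triisopropylsilane | ICC[C@]1(C)CCc2cc(O[Si](C(C)C)(C(C)C)C(C)C)c(C)c(C)c2O1
F10 | step 17 | (S)-{2-[2,7,8-trimethyl-6-(triisopropylsilyloxy)chroman-2-yl]ethyl}zinc iodide | I[Zn]CC[C@]1(C)CCc2cc(O[Si](C(C)C)(C(C)C)C(C)C)c(C)c(C)c2O1
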